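The runs were computed on assumed constants; scatter was added.

At the 40.0 min reading I found both earlier runs standing still, so I wrote this note for whoever took the bench.

| flask | left-handed substrate | right-handed substrate | reagent | free catalyst | racemization catalyst | remark | time |
|---|---|---|---|---|---|---|---|
| epsilon | 0.020 M | 0.020 M | 1.3 equiv | 0.05 mol% | 0.5 mol% | run made earlier |  |
| beta | 0.020 M | 0.020 M | 3 equiv | 0.05 mol% | 0.5 mol% | run made earlier |  |
| flask | 0.020 M | 0.020 M | 2.00 equiv | 0.05 mol% | 0.5 mol% |  | 40 min |

- epsilon (time / min: left-handed substrate / %, right-handed substrate / %, left-handed product / %): 3.00: 46.3, 48.3, 4.7; 6.00: 43.0, 46.0, 8.5; 12.0: 40.6, 45.9, 9.9; 20.0: 39.5, 45.4, 11.7; 40.0: 40.6, 44.0, 11.5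
- beta (time / min: left-handed substrate / %, right-handed substrate / %, left-handed product / %): 3.00: 40.0, 46.6, 9.9; 6.00: 35.2, 43.7, 16.3; 12.0: 30.8, 41.6, 19.3; 20.0: 29.5, 39.8, 22.3; 40.0: 30.5, 38.5, 22.2

(standard deviation of a reading: 0.5 percentage points)

* part of the left-handed substrate and right-handed substrate charged together that has reacted at 40 min
* excess of left-handed product over right-handed product in the product at 40 min
* excess of right-handed substrate over left-handed substrate among what is left of the two at 40 min

Against the two substrates together, epsilon held reagent 0.650 and beta 1.50. The flask held 1, since its 2.00 equiv count on the left-handed substrate alone. By 40.0 min epsilon had converted 15.4% with 76.3% of its reagent unused, and beta had converted 31.0% with 79.3% of its reagent unused. So neither run stopped for want of reagent, although by charge reagent was the limiting reagent in epsilon, with less reagent than substrates. I took the free catalyst to be dying on its own clock, with the rate first order in reagent and in substrate. Integrating that, with c the conversion and r the reagent ratio, gave: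

dose = ln[ r(1 − c) / (r − c) ] / (1 − r)

Epsilon gave 0.295 and beta 0.279. I carried their mean, 0.287, as the catalyst dose: rate constant times free catalyst times the substrates' charge, summed over the catalyst's whole life. It scales with the catalyst charge and ignores the reagent. At r = 1 the formula shrinks:

c = dose / (1 + dose) = 22.3%

I told my successor to expect that and to sample on time. In beta the substrate gap fell from 10 percentage points to 8 points between 20.0 min and 40.0 min, while left-handed product read 22.3% and 22.2%.

The forecast said “This shows catalyst death” and gave 22.5%, 47% and 7.6%. Its dose of 0.134 differs from mine, but its conversion stood near my figure.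

    reagent + free catalyst + left-handed substrate → free catalyst + left-handed product (k = 1.70 × 10⁵ L² mol⁻² min⁻¹)
    reagent + free catalyst + right-handed substrate → free catalyst + right-handed product (k = 57000 L² mol⁻² min⁻¹)
    left-handed substrate + racemization catalyst ⇌ right-handed substrate + racemization catalyst, rate k3*[racemization catalyst]*[left-handed substrate] forward; the back reaction follows from the equilibrium constant (k = 78.0 L mol⁻¹ min⁻¹)
    free catalyst → spent catalyst (k = 0.150 min⁻¹)

The flask gave 22.6%, 45.3% and 7.77%, within the forecast's tolerance. Free catalyst in the flask had a half-life of 4.6 min by its death step, shorter than the 20 min reagent needed by the left-handed step with everything held at its charge, and at 40.0 min spent catalyst stood at 99.8% with 77% of the reagent left. Read back, the flask's conversion gave a dose of 0.292 against my 0.287. The neighbour charged with 0.2 mol% of free catalyst carried a dose of 1.15, which reckoned to 53.5%, and its simulated conversion was 52.1%.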